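Ring B (C5–C10) of the target, read with its carbonyl at C9 instead of C7, is (S)-carvone. The isopropenyl carbon is C4 with both of its methyl groups, and the carvone stereocentre is C5. The route rests on disconnecting C3–C4. Hydrogen-atom transfer to the isopropenyl group of a C10-dialkylated carvone gives the tertiary C4 radical, which closes ring A 6-endo onto C3 of a 2-(phenylsulfonyl)allyl arm and delivers the trans-fused 11-nor-ent-drimane core in one operation. The precursor is carvone bearing a methyl group and that arm on C10, the arm anti to the isopropenyl group. Organocerium addition at C9 and oxidative enone transposition then place the side chain and the C7 ketone.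

Key step: step 5

Remark: atoms carry labdane numbers throughout; the C2 sulfone centre and the C9 carbinol centre are carried as epimer mixtures because both are erased later, and methyl hydrogen (S)-3-methylglutarate is assumed to be purchasable as the single enantiomer.

Step 1
Reactants: 1 phenyl vinyl sulfone
Product: 2 2-(phenylsulfonyl)prop-2-en-1-ol
Conditions: 37% aq. CH2O, DABCO, THF/H2O, rt
Reagents that add atoms: formaldehyde, C=O
Why: Morita–Baylis–Hillman reaction, in which DABCO adds to the vinyl sulfone, the α-sulfonyl carbanion is hydroxymethylated by formaldehyde and the amine is expelled again.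

Step 2
Reactants: 2 2-(phenylsulfonyl)prop-2-en-1-ol
Product: 3 3-bromo-2-(phenylsulfonyl)prop-1-ene (2-(phenylsulfonyl)allyl bromide)
Conditions: PBr3, Et2O, 0 °C
Reagents that add atoms: phosphorus tribromide, BrP(Br)Br
Why: bromination of a primary allylic alcohol through its phosphite ester, where direct and allylic displacement lead to the same bromide because the allyl unit is symmetric.

Step 3
Reactants: 4 (S)-carvone
Product: 6 (5S)-2,6-dimethyl-5-(prop-1-en-2-yl)cyclohex-2-en-1-one (6-methylcarvone; both C6 epimers), via lithium dienolate 5 (not isolated)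
Conditions: LiN(iPr)2 (1.05 equiv), THF, −78 °C; MeI, −78 → 0 °C
Reagents that add atoms: iodomethane, CI
Why: kinetic deprotonation at the α'-methylene (C10) gives the cross-conjugated dienolate, which is C-methylated in a standard enolate alkylation; the configuration at C10 does not matter because this centre is enolised again in step 4.

Step 4
Reactants: 6 (5S)-2,6-dimethyl-5-(prop-1-en-2-yl)cyclohex-2-en-1-one; 3 3-bromo-2-(phenylsulfonyl)prop-1-ene
Product: 8 (5R,6R)-2,6-dimethyl-6-[2-(phenylsulfonyl)prop-2-en-1-yl]-5-(prop-1-en-2-yl)cyclohex-2-en-1-one, via lithium dienolate 7 (not isolated)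
Conditions: LiN(iPr)2 (1.1 equiv), THF, −78 °C; then 3 (1.3 equiv), −78 → −20 °C
Reagents that add atoms: none
Why: enolate alkylation with an activated allylic bromide (SN2 and SN2' addition–elimination give the same product), in which the quaternary C10 centre is set by attack on the dienolate face anti to the neighbouring C5 isopropenyl group, the selectivity established for allylation of 6-methylcarvone.

Step 5
Reactants: 8 (5R,6R)-2,6-dimethyl-6-[2-(phenylsulfonyl)prop-2-en-1-yl]-5-(prop-1-en-2-yl)cyclohex-2-en-1-one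
Product: 11 (4aR,8aR)-2,5,5,8a-tetramethyl-7-(phenylsulfonyl)-4a,5,6,7,8,8a-hexahydronaphthalen-1(4H)-one (2-phenylsulfonyl-11-nor-ent-drim-7-en-9-one; both C2 epimers), via C4 tertiary radical 9 (not isolated), via C2 sulfonyl radical 10 (not isolated)
Conditions: Fe(acac)3 (30 mol%), PhSiH3 (2.5 equiv), EtOH/ethylene glycol 5:1, 60 °C, 0.02 M
Reagents that add atoms: none
Why: Proposed new method: Fe(acac)3 and PhSiH3 in ethanol should form an iron hydride that gives a hydrogen atom to the CH2 terminus of the isopropenyl group, so that C4 gains its second methyl group and becomes a nucleophilic tertiary radical; this radical adds to the unsubstituted terminus C3 of the sulfonylallyl arm, and the sulfonyl-stabilised C2 radical is reduced by divalent iron and protonated by ethanol. The closest known reaction type is the intermolecular iron-hydride reductive coupling of 1,1-disubstituted alkenes with vinyl sulfones and related acceptors, of which this is an intramolecular variant. Ring A (C10–C1–C2–C3–C4–C5) closes in the 6-endo-trig mode, because 5-exo attack at the sulfonyl-bearing C2 is polarity-mismatched, more hindered and would leave an unstabilised primary radical. The only new stereocentre, C2, is formed without control and is erased by desulfonylation, while the trans ring fusion is dictated by the existing C5 and C10 centres, whose isopropenyl group and allyl arm are trans-diequatorial. The step needs hydrogen-atom transfer to the isopropenyl group alone, which its higher electron density relative to the enone and the vinyl sulfone should secure, and high dilution keeps ring closure ahead of reduction of the C4 radical.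

Step 6
Reactants: 12 methyl hydrogen (S)-3-methylglutarate
Product: 13 methyl (S)-5-hydroxy-3-methylpentanoate
Conditions: BH3·SMe2 (1.2 equiv), THF, 0 °C → rt; then H2O
Reagents that add atoms: none
Why: chemoselective borane reduction of a carboxylic acid through its acyloxyborane in the presence of a methyl ester, which fixes the acid carbon as the future C15 without touching the stereocentre.

Step 7
Reactants: 13 methyl (S)-5-hydroxy-3-methylpentanoate
Product: 14 methyl (S)-5-(tert-butyldimethylsilyloxy)-3-methylpentanoate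
Conditions: TBSCl, imidazole, DMF, 0 °C → rt
Reagents that add atoms: tert-butyldimethylsilyl chloride, CC(C)(C)[Si](C)(C)Cl
Why: imidazole-promoted silylation of a primary alcohol, carried out at once so that the hydroxy ester cannot lactonise.

Step 8
Reactants: 14 methyl (S)-5-(tert-butyldimethylsilyloxy)-3-methylpentanoate
Product: 15 (R)-5-(tert-butyldimethylsilyloxy)-3-methylpentan-1-ol
Conditions: LiAlH4, THF, 0 °C; aq. NaOH work-up
Reagents that add atoms: none
Why: hydride reduction of the ester to the primary alcohol, to which the silyl ether is inert at 0 °C (the descriptor changes only through CIP priorities).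

Step 9
Reactants: 15 (R)-5-(tert-butyldimethylsilyloxy)-3-methylpentan-1-ol
Product: 16 (S)-tert-butyl[(5-iodo-3-methylpentyl)oxy]dimethylsilane
Conditions: I2, PPh3, imidazole, CH2Cl2, 0 °C → rt
Reagents that add atoms: iodine, [I][I]
Why: Appel-type iodination of a primary alcohol through its alkoxyphosphonium salt, an SN2 process remote from the stereocentre.

Step 10
Reactants: 16 (S)-tert-butyl[(5-iodo-3-methylpentyl)oxy]dimethylsilane; 11 (4aR,8aR)-2,5,5,8a-tetramethyl-7-(phenylsulfonyl)-4a,5,6,7,8,8a-hexahydronaphthalen-1(4H)-one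
Product: 19 (4aR,8aR)-1-[(3R)-5-(tert-butyldimethylsilyloxy)-3-methylpentyl]-2,5,5,8a-tetramethyl-7-(phenylsulfonyl)-1,4,4a,5,6,7,8,8a-octahydronaphthalen-1-ol (C9 carbinol; epimers at C9 and C2), via alkyllithium 17 (not isolated), via alkylcerium dichloride 18 (not isolated)
Conditions: 16 (2 equiv), t-BuLi (4.1 equiv), Et2O, −78 °C; CeCl3 (2.2 equiv), THF, −78 °C; then 11, −78 → −40 °C; aq. NH4Cl
Reagents that add atoms: none
Why: iodine–lithium exchange and transmetalation give a weakly basic alkylcerium dichloride that should add 1,2 to the hindered C9 enone carbonyl without deprotonating the sulfone α-position (organocerium carbonyl addition); the new C9 centre, formed by attack anti to the axial C10 methyl group, is irrelevant because C9 becomes sp2 in step 12.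

Step 11
Reactants: 19 (4aR,8aR)-1-[(3R)-5-(tert-butyldimethylsilyloxy)-3-methylpentyl]-2,5,5,8a-tetramethyl-7-(phenylsulfonyl)-1,4,4a,5,6,7,8,8a-octahydronaphthalen-1-ol
Product: 20 (4aR,8aR)-1-[(3R)-5-(tert-butyldimethylsilyloxy)-3-methylpentyl]-2,5,5,8a-tetramethyl-1,4,4a,5,6,7,8,8a-octahydronaphthalen-1-ol (C9 epimers)
Conditions: 6% Na/Hg, Na2HPO4, MeOH/THF, −20 → 0 °C
Reagents that add atoms: none
Why: reductive desulfonylation by electron transfer to the phenyl sulfone followed by protonation of the C2 carbanion, which the tertiary allylic alcohol and silyl ether tolerate now that the enone is masked.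

Step 12
Reactants: 20 (4aR,8aR)-1-[(3R)-5-(tert-butyldimethylsilyloxy)-3-methylpentyl]-2,5,5,8a-tetramethyl-1,4,4a,5,6,7,8,8a-octahydronaphthalen-1-ol
Product: 23 (4aR,8aR)-4-[(3R)-5-(tert-butyldimethylsilyloxy)-3-methylpentyl]-3,4a,8,8-tetramethyl-4a,5,6,7,8,8a-hexahydronaphthalen-2(1H)-one, via C9 chlorochromate ester 21 (not isolated), via C7 chlorochromate ester 22 (not isolated)
Conditions: pyridinium chlorochromate [C5H5NH][CrO3Cl] (3 equiv), 4 Å MS, CH2Cl2, rt
Reagents that add atoms: pyridinium chlorochromate, [O-][Cr](=O)(=O)Cl.c1cc[nH+]cc1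
Why: Babler–Dauben oxidative transposition, in which the tertiary C9 chlorochromate ester undergoes a [3,3]-sigmatropic shift to the secondary C7 ester and is oxidised to the C7 ketone with the alkene moved to C8=C9.

Step 13
Reactants: 23 (4aR,8aR)-4-[(3R)-5-(tert-butyldimethylsilyloxy)-3-methylpentyl]-3,4a,8,8-tetramethyl-4a,5,6,7,8,8a-hexahydronaphthalen-2(1H)-one
Product: 26 (3R)-3-methyl-5-[(4aR,8aR)-2,5,5,8a-tetramethyl-3-oxo-3,4,4a,5,6,7,8,8a-octahydronaphthalen-1-yl]pentanoic acid, via primary alcohol 24 (not isolated), via aldehyde 25 (not isolated)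
Conditions: CrO3, H2SO4, H2O (Jones reagent), acetone, 0 °C → rt
Reagents that add atoms: water, O
Why: Jones oxidation applied directly to the primary silyl ether, where the acidic hexavalent chromium medium cleaves the TBS group and oxidises the freed alcohol through the aldehyde hydrate to the acid, leaving the tetrasubstituted enone and the non-epimerisable C13 centre untouched.

Step 14
Reactants: 26 (3R)-3-methyl-5-[(4aR,8aR)-2,5,5,8a-tetramethyl-3-oxo-3,4,4a,5,6,7,8,8a-octahydronaphthalen-1-yl]pentanoic acid; 27 (S)-solketal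
Product: 28 [(4R)-2,2-dimethyl-1,3-dioxolan-4-yl]methyl (3R)-3-methyl-5-[(4aR,8aR)-2,5,5,8a-tetramethyl-3-oxo-3,4,4a,5,6,7,8,8a-octahydronaphthalen-1-yl]pentanoate
Conditions: DCC, DMAP (cat.), CH2Cl2, 0 °C → rt
Reagents that add atoms: none
Why: Steglich esterification of the acid with the primary hydroxyl of solketal through the O-acylisourea and acylpyridinium, which touches no stereocentre (the dioxolane descriptor changes only through CIP priorities).

Step 15
Reactants: 28 [(4R)-2,2-dimethyl-1,3-dioxolan-4-yl]methyl (3R)-3-methyl-5-[(4aR,8aR)-2,5,5,8a-tetramethyl-3-oxo-3,4,4a,5,6,7,8,8a-octahydronaphthalen-1-yl]pentanoate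
Product: 29 (2R)-2,3-dihydroxypropyl (3R)-3-methyl-5-[(4aR,8aR)-2,5,5,8a-tetramethyl-3-oxo-3,4,4a,5,6,7,8,8a-octahydronaphthalen-1-yl]pentanoate (CNP0316600.2)
Conditions: AcOH/H2O 4:1, 40 °C
Reagents that add atoms: none
Why: acid-catalysed acetal hydrolysis releases the 1,2-diol, and the mild acid and low temperature should keep 1,2-acyl migration (which would scramble the glycerol centre) negligible while the ester and enone survive.

Compound list
1 | phenyl vinyl sulfone | C=CS(=O)(=O)c1ccccc1 | starting material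
2 | 2-(phenylsulfonyl)prop-2-en-1-ol | C=C(CO)S(=O)(=O)c1ccccc1 | intermediate
3 | 3-bromo-2-(phenylsulfonyl)prop-1-ene (2-(phenylsulfonyl)allyl bromide) | C=C(CBr)S(=O)(=O)c1ccccc1 | intermediate
4 | (S)-carvone | C=C(C)[C@H]1CC=C(C)C(=O)C1 | starting material
5 | lithium dienolate of 4 (not isolated) | C=C(C)[C@H]1CC=C(C)C(O[Li])=C1 | intermediate
6 | (5S)-2,6-dimethyl-5-(prop-1-en-2-yl)cyclohex-2-en-1-one (6-methylcarvone; both C6 epimers) | C=C(C)[C@H]1CC=C(C)C(=O)C1C | intermediate
7 | lithium dienolate of 6 (not isolated) | C=C(C)[C@H]1CC=C(C)C(O[Li])=C1C | intermediate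
8 | (5R,6R)-2,6-dimethyl-6-[2-(phenylsulfonyl)prop-2-en-1-yl]-5-(prop-1-en-2-yl)cyclohex-2-en-1-one | CC1=CC[C@H](C(C)=C)[C@@](C)(CC(=C)S(=O)(=O)c2ccccc2)C1=O | intermediate
9 | C4 tertiary radical from 8 (not isolated) | CC1=CC[C@H]([C](C)C)[C@@](C)(CC(=C)S(=O)(=O)c2ccccc2)C1=O | intermediate
10 | C2 sulfonyl-stabilised radical after ring closure (not isolated) | CC1=CC[C@@H]2C(C)(C)C[C](S(=O)(=O)c3ccccc3)C[C@@]2(C)C1=O | intermediate
11 | (4aR,8aR)-2,5,5,8a-tetramethyl-7-(phenylsulfonyl)-4a,5,6,7,8,8a-hexahydronaphthalen-1(4H)-one (2-phenylsulfonyl-11-nor-ent-drim-7-en-9-one; both C2 epimers) | CC1=CC[C@@H]2C(C)(C)CC(S(=O)(=O)c3ccccc3)C[C@@]2(C)C1=O | intermediate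
12 | methyl hydrogen (S)-3-methylglutarate | COC(=O)C[C@@H](C)CC(=O)O | starting material
13 | methyl (S)-5-hydroxy-3-methylpentanoate | COC(=O)C[C@@H](C)CCO | intermediate
14 | methyl (S)-5-(tert-butyldimethylsilyloxy)-3-methylpentanoate | COC(=O)C[C@@H](C)CCO[Si](C)(C)C(C)(C)C | intermediate
15 | (R)-5-(tert-butyldimethylsilyloxy)-3-methylpentan-1-ol | OCC[C@@H](C)CCO[Si](C)(C)C(C)(C)C | intermediate
16 | (S)-tert-butyl[(5-iodo-3-methylpentyl)oxy]dimethylsilane | ICC[C@@H](C)CCO[Si](C)(C)C(C)(C)C | intermediate
17 | [(3R)-5-(tert-butyldimethylsilyloxy)-3-methylpentyl]lithium (not isolated) | [Li]CC[C@@H](C)CCO[Si](C)(C)C(C)(C)C | intermediate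
18 | dichloro[(3S)-5-(tert-butyldimethylsilyloxy)-3-methylpentyl]cerium (not isolated) | Cl[Ce](Cl)CC[C@@H](C)CCO[Si](C)(C)C(C)(C)C | intermediate
19 | (4aR,8aR)-1-[(3R)-5-(tert-butyldimethylsilyloxy)-3-methylpentyl]-2,5,5,8a-tetramethyl-7-(phenylsulfonyl)-1,4,4a,5,6,7,8,8a-octahydronaphthalen-1-ol (epimers at C9 and C2) | CC1=CC[C@@H]2C(C)(C)CC(S(=O)(=O)c3ccccc3)C[C@@]2(C)C1(O)CC[C@@H](C)CCO[Si](C)(C)C(C)(C)C | intermediate
20 | (4aR,8aR)-1-[(3R)-5-(tert-butyldimethylsilyloxy)-3-methylpentyl]-2,5,5,8a-tetramethyl-1,4,4a,5,6,7,8,8a-octahydronaphthalen-1-ol (C9 epimers) | CC1=CC[C@@H]2C(C)(C)CCC[C@@]2(C)C1(O)CC[C@@H](C)CCO[Si](C)(C)C(C)(C)C | intermediate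
21 | C9 chlorochromate ester of 20 (not isolated) | CC1=CC[C@@H]2C(C)(C)CCC[C@@]2(C)C1(O[Cr](=O)(=O)Cl)CC[C@@H](C)CCO[Si](C)(C)C(C)(C)C | intermediate
22 | transposed C7 chlorochromate ester with C8=C9 alkene (not isolated) | CC1=C(CC[C@@H](C)CCO[Si](C)(C)C(C)(C)C)[C@]2(C)CCCC(C)(C)[C@H]2CC1O[Cr](=O)(=O)Cl | intermediate
23 | (4aR,8aR)-4-[(3R)-5-(tert-butyldimethylsilyloxy)-3-methylpentyl]-3,4a,8,8-tetramethyl-4a,5,6,7,8,8a-hexahydronaphthalen-2(1H)-one | CC1=C(CC[C@@H](C)CCO[Si](C)(C)C(C)(C)C)[C@]2(C)CCCC(C)(C)[C@H]2CC1=O | intermediate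
24 | (4aR,8aR)-4-[(3R)-5-hydroxy-3-methylpentyl]-3,4a,8,8-tetramethyl-4a,5,6,7,8,8a-hexahydronaphthalen-2(1H)-one (not isolated) | CC1=C(CC[C@@H](C)CCO)[C@]2(C)CCCC(C)(C)[C@H]2CC1=O | intermediate
25 | (3R)-3-methyl-5-[(4aR,8aR)-2,5,5,8a-tetramethyl-3-oxo-3,4,4a,5,6,7,8,8a-octahydronaphthalen-1-yl]pentanal (not isolated) | CC1=C(CC[C@@H](C)CC=O)[C@]2(C)CCCC(C)(C)[C@H]2CC1=O | intermediate
26 | (3R)-3-methyl-5-[(4aR,8aR)-2,5,5,8a-tetramethyl-3-oxo-3,4,4a,5,6,7,8,8a-octahydronaphthalen-1-yl]pentanoic acid | CC1=C(CC[C@@H](C)CC(=O)O)[C@]2(C)CCCC(C)(C)[C@H]2CC1=O | intermediate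
27 | (S)-solketal, [(4S)-2,2-dimethyl-1,3-dioxolan-4-yl]methanol | CC1(C)OC[C@H](CO)O1 | starting material
28 | [(4R)-2,2-dimethyl-1,3-dioxolan-4-yl]methyl (3R)-3-methyl-5-[(4aR,8aR)-2,5,5,8a-tetramethyl-3-oxo-3,4,4a,5,6,7,8,8a-octahydronaphthalen-1-yl]pentanoate | CC1=C(CC[C@@H](C)CC(=O)OC[C@H]2COC(C)(C)O2)[C@]3(C)CCCC(C)(C)[C@H]3CC1=O | intermediate
29 | (2R)-2,3-dihydroxypropyl (3R)-3-methyl-5-[(4aR,8aR)-2,5,5,8a-tetramethyl-3-oxo-3,4,4a,5,6,7,8,8a-octahydronaphthalen-1-yl]pentanoate (CNP0316600.2) | CC1=C(CC[C@@H](C)CC(=O)OC[C@H](O)CO)[C@]2(C)CCCC(C)(C)[C@H]2CC1=O | target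

Total step count: 15. Longest linear sequence: 10 steps (steps 6–15, from methyl hydrogen (S)-3-methylglutarate; 9 steps from (S)-carvone).

Steps most likely to fail

Step 5 (labelled step). What may go wrong: the iron hydride may give hydrogen atoms to the vinyl sulfone or the enone, or the C4 radical may be reduced before it reaches C3, so that ring A does not close. The fallback uses known chemistry, sets out from 8 and returns at 11. Markovnikov hydrobromination of the isopropenyl group with HBr in AcOH at 0 °C (the classical hydrobromination of carvone; the electron-poor enone and vinyl sulfone should not add HBr) would give the tertiary bromide (5S,6R)-5-(2-bromopropan-2-yl)-2,6-dimethyl-6-[2-(phenylsulfonyl)prop-2-en-1-yl]cyclohex-2-en-1-one F1. Slow addition of Bu3SnH with AIBN in benzene at 80 °C would then generate the same C4 radical by bromine abstraction at low hydride concentration, a tin-hydride radical cyclisation onto an activated alkene, and hydrogen transfer from tin to the C2 radical would give 11.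

Step 10. What may go wrong: proton transfer from the sulfone α-position (C2) or γ-enolisation may consume the organometallic faster than it adds to the hindered C9 carbonyl. The fallback sets out from 11 and returns at 20, at the cost of two extra steps. Luche reduction (NaBH4, CeCl3·7H2O, MeOH, 0 °C) would mask the enone as the allylic alcohol (4aR,8aR)-2,5,5,8a-tetramethyl-7-(phenylsulfonyl)-1,4,4a,5,6,7,8,8a-octahydronaphthalen-1-ol F2. Desulfonylation with 6% Na/Hg and Na2HPO4 in MeOH would give (4aR,8aR)-2,5,5,8a-tetramethyl-1,4,4a,5,6,7,8,8a-octahydronaphthalen-1-ol F3. Dess–Martin oxidation would restore the enone as (4aR,8aR)-2,5,5,8a-tetramethyl-4a,5,6,7,8,8a-hexahydronaphthalen-1(4H)-one F4, which has no acidic sulfone proton. Addition of 18 to this ketone under the conditions of step 10 would give 20 directly, so step 11 is no longer needed.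

Step 4. What may go wrong: the dienolate may add to the vinyl sulfone of the product already formed, react at oxygen, or lose facial selectivity with the very reactive electrophile. The fallback sets out from 6 (through 7) and returns at 8. Alkylation with 2,3-dibromopropene, an ordinary allylic bromide expected to show the anti selectivity of allyl bromide, would give (5R,6R)-6-(2-bromoprop-2-en-1-yl)-2,6-dimethyl-5-(prop-1-en-2-yl)cyclohex-2-en-1-one F5. Copper-catalysed coupling of its vinyl bromide with PhSO2Na (CuI, L-proline sodium salt, DMSO, 90 °C) would then install the sulfone and give 8.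

Further compounds
F1 | step 5 | (5S,6R)-5-(2-bromopropan-2-yl)-2,6-dimethyl-6-[2-(phenylsulfonyl)prop-2-en-1-yl]cyclohex-2-en-1-one | CC1=CC[C@H](C(C)(C)Br)[C@@](C)(CC(=C)S(=O)(=O)c2ccccc2)C1=O
F2 | step 10 | (4aR,8aR)-2,5,5,8a-tetramethyl-7-(phenylsulfonyl)-1,4,4a,5,6,7,8,8a-octahydronaphthalen-1-ol (epimers at C9 and C2) | CC1=CC[C@@H]2C(C)(C)CC(S(=O)(=O)c3ccccc3)C[C@@]2(C)C1O
F3 | step 10 | (4aR,8aR)-2,5,5,8a-tetramethyl-1,4,4a,5,6,7,8,8a-octahydronaphthalen-1-ol (C9 epimers) | CC1=CC[C@@H]2C(C)(C)CCC[C@@]2(C)C1O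
F4 | step 10 | (4aR,8aR)-2,5,5,8a-tetramethyl-4a,5,6,7,8,8a-hexahydronaphthalen-1(4H)-one (11-nor-ent-drim-7-en-9-one) | CC1=CC[C@@H]2C(C)(C)CCC[C@@]2(C)C1=O
F5 | step 4 | (5R,6R)-6-(2-bromoprop-2-en-1-yl)-2,6-dimethyl-5-(prop-1-en-2-yl)cyclohex-2-en-1-one | CC1=CC[C@H](C(C)=C)[C@@](C)(CC(Br)=C)C1=O
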